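**Strategy.** The route rests on one disconnection: the C9–C10 bond (numbering from the lactone carbonyl C1) inside the unfunctionalised polymethylene arc C2–C25 of the 27-membered oxacycle. Two neighbouring ring methylenes with no function nearby are the hydrogenated trace of an olefin, so ring-closing olefin metathesis of the open-chain diene ester octadec-17-en-1-yl dec-9-enoate unites two terminal sp2 carbons of like polarity as C9=C10, expels ethene and closes the strain-free macrocycle; hydrogen admitted to the same vessel lets the ruthenium residue saturate that bond, so one operation delivers the target. The diene ester is assembled from dec-9-enoic acid and a C18 alkenol made by copper-catalysed Grignard coupling.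

Key step: step 3

Remark on the chemistry: the target has no stereocentre, and the E/Z composition of the intermediate ring olefin is immaterial because that double bond is hydrogenated in the same operation.

**Step 1**
Reactants: 1 11-bromoundec-1-ene; 2 7-bromoheptan-1-ol
Product: 5 octadec-17-en-1-ol, via undec-10-enylmagnesium bromide 3 (not isolated), via bromomagnesium 7-bromoheptan-1-olate 4 (not isolated)
Conditions: Mg turnings, THF, 40 °C (1 to 3, 2.5 equiv); then 2, Li2CuCl4 (3 mol %), THF, −20 °C to rt; aq NH4Cl
Reagents that add atoms: none
Why: Copper-catalysed Csp3–Csp3 Grignard cross-coupling (Kochi coupling), in which the first equivalent of 3 only deprotonates the hydroxyl of 2 to the inert alkoxide 4 and a further equivalent displaces the unhindered primary bromide through a transient alkylcuprate, the remote terminal alkene being a spectator.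

**Step 2**
Reactants: 5 octadec-17-en-1-ol; 6 dec-9-enoic acid
Product: 7 octadec-17-en-1-yl dec-9-enoate
Conditions: DCC, DMAP (10 mol %), CH2Cl2, 0 °C to rt
Reagents that add atoms: none
Why: Steglich esterification, in which the O-acylisourea formed from 6 and DCC is relayed by DMAP as an acylpyridinium ion to the primary alcohol under neutral conditions that leave both terminal alkenes in place.

**Step 3**
Reactants: 7 octadec-17-en-1-yl dec-9-enoate
Product: 9 26-hexacosanolide, via oxacycloheptacos-10-en-2-one 8 (not isolated)
Conditions: first-generation Grubbs catalyst RuCl2(=CHPh)(PCy3)2 (5 mol %), CH2Cl2 (2 mM, slow addition of 7), reflux, Ar purge; then H2 (50 atm), 50 °C, same vessel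
Reagents that add atoms: none
Why: The ruthenium benzylidene engages one monosubstituted alkene of 7 by [2+2] cycloaddition and cycloreversion, and the resulting chain-bound alkylidene captures the other terminus through a ruthenacyclobutane whose collapse forms C9=C10, releases the ring and passes the metal on as its methylidene, with loss of ethene driving the equilibrium. The closest known reaction type is ring-closing metathesis of ω-alkenyl ω-alkenoates to macrolactones, followed by hydrogenation through the hydride RuHCl(H2)(PCy3)2 that the spent carbene should give under H2 (tandem metathesis–hydrogenation). The single ring closed is the 27-membered lactone, by end-to-end macrocyclisation of an α,ω-diene, a strain-free large-ring closure under entropic control. No stereocentre arises, and the E/Z mixture of 8 converges on one saturated product. The step needs ring closure to win over acyclic diene metathesis oligomerisation, which 2 mM dilution, slow addition and the reversibility that lets oligomers back-bite to the ring should secure, and it needs the double bonds to stay in place before closure (migration would give ring-contracted homologues), which the phosphine-only first-generation catalyst at 40 °C should secure. Both olefins are unhindered monosubstituted termini lying seven or more atoms from the ester, so no carbonyl chelate should deactivate the carbene, and the ester is not touched by the hydrogenation.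

**Compound list**
1 | 11-bromoundec-1-ene | C=CCCCCCCCCCBr | starting material
2 | 7-bromoheptan-1-ol | OCCCCCCCBr | starting material
3 | undec-10-enylmagnesium bromide | C=CCCCCCCCCC[Mg]Br | intermediate
4 | bromomagnesium 7-bromoheptan-1-olate | BrCCCCCCCO[Mg]Br | intermediate
5 | octadec-17-en-1-ol | C=CCCCCCCCCCCCCCCCCO | intermediate
6 | dec-9-enoic acid | C=CCCCCCCCC(=O)O | starting material
7 | octadec-17-en-1-yl dec-9-enoate | C=CCCCCCCCC(=O)OCCCCCCCCCCCCCCCCC=C | intermediate
8 | oxacycloheptacos-10-en-2-one (hexacos-9-en-26-olide, E/Z mixture) | O=C1CCCCCCCC=CCCCCCCCCCCCCCCCCO1 | intermediate
9 | 26-hexacosanolide (oxacycloheptacosan-2-one) | O=C1CCCCCCCCCCCCCCCCCCCCCCCCCO1 | target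

**Total step count:** 3
**Longest linear sequence:** 3 steps (1 to 5 to 7 to 9; acid 6 enters at step 2)

**Steps most likely to fail**

Step 3 (key step). Intermolecular acyclic diene metathesis may outrun ring closure, double-bond migration before closure may lead to ring contraction, or the ruthenium residue may stall before hydrogenation is complete. The fallback sets out from 7 and keeps the same bond construction with a different reaction. Ozonolysis of both terminal alkenes (O3, CH2Cl2, −78 °C; then PPh3) should give 17-oxoheptadecyl 9-oxononanoate F1. Intramolecular McMurry coupling of the two aldehyde carbons with low-valent titanium (TiCl3, Zn(Cu), DME, reflux, syringe-pump addition) should then close the ring at C9=C10, the aldehydes coupling much faster than the remote ester can react. This comes back to the route at 8, which is isolated and hydrogenated separately (H2, Pd/C, EtOAc, rt) to 9.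

Step 1. The precipitating magnesium alkoxide may stall the coupling while the excess Grignard reagent is consumed by homocoupling. The fallback sets out from 2 and masks the hydroxyl as the very ester needed later. Steglich esterification of 2 with 6 (DCC, DMAP, CH2Cl2) should give 7-bromoheptyl dec-9-enoate F2. Copper-catalysed coupling of F2 with 3 (1.2 equiv, Li2CuCl4 3 mol %, NMP 4 equiv, THF, 0 °C, slow addition) should be chemoselective for the C–Br bond over the ester. This comes back to the route at 7 and bypasses 5 and step 2.

Step 2. The O-acylisourea may rearrange to the unreactive N-acylurea, and urea may be carried along with the waxy ester. The fallback sets out from 5 and forms the alkyl–oxygen bond in place of the acyl–oxygen bond. Mesylation (MsCl, Et3N, CH2Cl2, 0 °C) should give octadec-17-en-1-yl methanesulfonate F3. Displacement by the caesium salt of 6 (Cs2CO3, DMF, 60 °C) should then give the ester, coming back to the route at 7.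

**Further compounds**
F1 | step 3 | 17-oxoheptadecyl 9-oxononanoate | O=CCCCCCCCC(=O)OCCCCCCCCCCCCCCCCC=O
F2 | step 1 | 7-bromoheptyl dec-9-enoate | C=CCCCCCCCC(=O)OCCCCCCCBr
F3 | step 2 | octadec-17-en-1-yl methanesulfonate | C=CCCCCCCCCCCCCCCCCOS(C)(=O)=O
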